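**Retrosynthetic overview**
- The target is 8-hydroxy-6,7-dimethoxyflavone carrying a 3-hydroxy-4,5-dimethoxyphenyl ring B. It is reached from 7,8-catechol 10 by selective 7-O-methylation and hydrogenolysis of the ring B benzyl ether.
- Key disconnection O1–C8a: ring C is closed by anodic oxidation of the catechol ring of 1,3-diketone 8 to its ortho-quinone, followed by intramolecular oxa-Michael addition of the diketone enol oxygen.
- The strategy rests on C8a of ring A, which lies between the oxygen-bearing C8 and C4a (which carries the C4 carbonyl). In the 7,8-quinone, C8a is the β-carbon of the C4 enone and the δ-carbon of the dienone from C7=O, whereas the other ortho carbon, C5, is made electron-rich by the C6 methoxy group.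
- Diketone 8 comes from a crossed Claisen condensation of bis-MOM acetophenone 4 (from aldehyde 1) with benzyl-protected ester 6 (from ester 5), then MOM removal.
- Rings A and B are purchased; ring C is the only ring formed (step 7).

Key step: step 7

Assumptions: methyl 3-hydroxy-4,5-dimethoxybenzoate 5 is taken as a catalogue compound. The 1,3-diketones are drawn in the diketo form although they are largely enolised. Alcohol 3 is racemic and its stereocentre is removed in step 3.

**Route**

Step 1
Reactants: 1 3,4-dihydroxy-5-methoxybenzaldehyde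
Product: 2 3-methoxy-4,5-bis(methoxymethoxy)benzaldehyde
Conditions: MOMCl, i-Pr2NEt, CH2Cl2, 0 °C to rt
Reagents that add atoms: chloromethyl methyl ether (MOMCl), COCCl
Why: Williamson-type O-alkylation of both phenols by the reactive α-chloro ether under amine base should give the bis-acetal without touching the aldehyde.

Step 2
Reactants: 2 3-methoxy-4,5-bis(methoxymethoxy)benzaldehyde
Product: 3 1-[3-methoxy-4,5-bis(methoxymethoxy)phenyl]ethanol (racemic)
Conditions: MeMgBr, THF, 0 °C
Reagents that add atoms: methylmagnesium bromide, C[Mg]Br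
Why: Grignard 1,2-addition to the aryl aldehyde is compatible with MOM and methyl ethers; the carbinol centre is formed racemic on purpose because step 3 removes it.

Step 3
Reactants: 3 1-[3-methoxy-4,5-bis(methoxymethoxy)phenyl]ethanol
Product: 4 1-[3-methoxy-4,5-bis(methoxymethoxy)phenyl]ethanone
Conditions: Dess–Martin periodinane, CH2Cl2, rt
Reagents that add atoms: none
Why: Dess–Martin oxidation of a secondary benzylic alcohol to the aryl methyl ketone runs under near-neutral conditions that the MOM acetals tolerate.

Step 4
Reactants: 5 methyl 3-hydroxy-4,5-dimethoxybenzoate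
Product: 6 methyl 3-(benzyloxy)-4,5-dimethoxybenzoate
Conditions: BnBr, K2CO3, DMF, rt
Reagents that add atoms: benzyl bromide, BrCc1ccccc1
Why: Williamson ether synthesis on the single free phenol masks the future 3'-OH so that it survives the anodic step and the later methylation.

Step 5
Reactants: 4 1-[3-methoxy-4,5-bis(methoxymethoxy)phenyl]ethanone; 6 methyl 3-(benzyloxy)-4,5-dimethoxybenzoate
Product: 7 1-[3-(benzyloxy)-4,5-dimethoxyphenyl]-3-[3-methoxy-4,5-bis(methoxymethoxy)phenyl]propane-1,3-dione
Conditions: NaH, THF, reflux; then aq. HCl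
Reagents that add atoms: none
Why: Crossed Claisen condensation of the sodium enolate of the methyl ketone with a non-enolisable methyl ester is driven forward by deprotonation of the 1,3-diketone, and all ethers and acetals are base-stable.

Step 6
Reactants: 7 1-[3-(benzyloxy)-4,5-dimethoxyphenyl]-3-[3-methoxy-4,5-bis(methoxymethoxy)phenyl]propane-1,3-dione
Product: 8 1-[3-(benzyloxy)-4,5-dimethoxyphenyl]-3-(3,4-dihydroxy-5-methoxyphenyl)propane-1,3-dione
Conditions: 2 M aq. HCl, MeOH–THF, 45 °C, Ar
Reagents that add atoms: none
Why: Acid-catalysed acetal exchange transfers both MOM groups to methanol as dimethoxymethane, while the benzyl ether, the methyl ethers and the 1,3-diketone are inert to dilute acid.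

Step 7
Reactants: 8 1-[3-(benzyloxy)-4,5-dimethoxyphenyl]-3-(3,4-dihydroxy-5-methoxyphenyl)propane-1,3-dione
Product: 10 2-[3-(benzyloxy)-4,5-dimethoxyphenyl]-7,8-dihydroxy-6-methoxy-4H-chromen-4-one, via ortho-quinone 9 (not isolated)
Conditions: divided cell, graphite-felt anode, Pt cathode, controlled potential about +0.45 V against Ag/AgCl (set from a preliminary voltammogram), about 2 F/mol, MeCN/0.2 M aq. NaOAc–AcOH buffer (pH 6) 1:1, 5 mM, rt, Ar; work-up with aq. Na2S2O4
Reagents that add atoms: none
Why: Proposed new method: the catechol ring of 8 is the only group oxidised at this potential and loses two electrons and two protons to give ortho-quinone 9, in which the ring CH flanked by the aroyl-bearing carbon and the quinone carbonyl (future C8a) is at once the β-carbon of the aryl ketone enone and the δ-terminus of the dienone running from the future C7 carbonyl; the enol oxygen of the 1,3-diketone adds to it and loss of the C8a proton re-aromatises the ring to the catechol of 10. The closest known reaction type is the anodic oxidation of catechols in the presence of 1,3-dicarbonyl compounds, in which Michael addition to the electrogenerated quinone leads to benzofurans and coumestans, but closure of a pyranone ring by an enol oxygen on such a quinone is not established. Ring C closes in a 6-endo-trig oxa-Michael mode, O1 attacking C8a of the C4a=C8a double bond that lies inside the new ring. No stereocentre is formed. The step needs attack at C8a and not at the other ortho carbon C5, O-attack and not C-attack, and cyclisation before intermolecular coupling: C5 is only the β-carbon of the C7 enone and is made electron-rich by the C6 methoxy group on the same double bond while C8a is activated twice, the central diketone carbon could reach either ortho carbon only through a four-membered ring, and high dilution holds back bimolecular addition. Passing close to the theoretical charge and washing with Na2S2O4 should return any over-oxidised quinone of 10 to the catechol.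

Step 8
Reactants: 10 2-[3-(benzyloxy)-4,5-dimethoxyphenyl]-7,8-dihydroxy-6-methoxy-4H-chromen-4-one
Product: 11 2-[3-(benzyloxy)-4,5-dimethoxyphenyl]-8-hydroxy-6,7-dimethoxy-4H-chromen-4-one
Conditions: MeI (1.05 equiv), NaHCO3 (1.1 equiv), DMF, 40 °C
Reagents that add atoms: iodomethane, CI
Why: Regioselective mono-O-alkylation (SN2) should occur at the 7-OH, which is para to C4a and conjugated with the C4 carbonyl and therefore the phenol ionised by hydrogencarbonate, as in the 4-O-alkylation of 3,4-dihydroxybenzaldehyde.

Step 9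
Reactants: 11 2-[3-(benzyloxy)-4,5-dimethoxyphenyl]-8-hydroxy-6,7-dimethoxy-4H-chromen-4-one
Product: 12 8-hydroxy-2-(3-hydroxy-4,5-dimethoxyphenyl)-6,7-dimethoxy-4H-chromen-4-one
Conditions: H2 (1 atm), Pd/C, EtOAc–MeOH, rt
Reagents that add atoms: none
Why: Catalytic hydrogenolysis cleaves the benzyl ether to the phenol and toluene, while the conjugated chromone C2=C3 bond and the methyl ethers should be unaffected at ambient pressure.

**Compound list**

1 | 3,4-dihydroxy-5-methoxybenzaldehyde | COc1cc(C=O)cc(O)c1O | starting material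
2 | 3-methoxy-4,5-bis(methoxymethoxy)benzaldehyde | COCOc1cc(C=O)cc(OC)c1OCOC | intermediate
3 | 1-[3-methoxy-4,5-bis(methoxymethoxy)phenyl]ethanol (racemic) | COCOc1cc(C(C)O)cc(OC)c1OCOC | intermediate
4 | 1-[3-methoxy-4,5-bis(methoxymethoxy)phenyl]ethanone | COCOc1cc(C(C)=O)cc(OC)c1OCOC | intermediate
5 | methyl 3-hydroxy-4,5-dimethoxybenzoate | COc1cc(C(=O)OC)cc(O)c1OC | starting material
6 | methyl 3-(benzyloxy)-4,5-dimethoxybenzoate | COc1cc(C(=O)OC)cc(OCc2ccccc2)c1OC | intermediate
7 | 1-[3-(benzyloxy)-4,5-dimethoxyphenyl]-3-[3-methoxy-4,5-bis(methoxymethoxy)phenyl]propane-1,3-dione | COCOc1cc(C(=O)CC(=O)c2cc(OC)c(OC)c(OCc3ccccc3)c2)cc(OC)c1OCOC | intermediate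
8 | 1-[3-(benzyloxy)-4,5-dimethoxyphenyl]-3-(3,4-dihydroxy-5-methoxyphenyl)propane-1,3-dione | COc1cc(C(=O)CC(=O)c2cc(OC)c(OC)c(OCc3ccccc3)c2)cc(O)c1O | intermediate
9 | 5-{3-[3-(benzyloxy)-4,5-dimethoxyphenyl]-3-oxopropanoyl}-3-methoxycyclohexa-3,5-diene-1,2-dione (ortho-quinone, not isolated) | COC1=CC(C(=O)CC(=O)c2cc(OC)c(OC)c(OCc3ccccc3)c2)=CC(=O)C1=O | intermediate
10 | 2-[3-(benzyloxy)-4,5-dimethoxyphenyl]-7,8-dihydroxy-6-methoxy-4H-chromen-4-one | COc1cc2c(=O)cc(-c3cc(OC)c(OC)c(OCc4ccccc4)c3)oc2c(O)c1O | intermediate
11 | 2-[3-(benzyloxy)-4,5-dimethoxyphenyl]-8-hydroxy-6,7-dimethoxy-4H-chromen-4-one | COc1cc2c(=O)cc(-c3cc(OC)c(OC)c(OCc4ccccc4)c3)oc2c(O)c1OC | intermediate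
12 | 8-hydroxy-2-(3-hydroxy-4,5-dimethoxyphenyl)-6,7-dimethoxy-4H-chromen-4-one | COc1cc(-c2cc(=O)c3cc(OC)c(OC)c(O)c3o2)cc(O)c1OC | target

**Step count**

Total steps: 9. Longest linear sequence: 8 steps (steps 1, 2, 3, 5, 6, 7, 8, 9); step 4 is the one-step side branch.

**Steps most likely to fail**

1. Step 7 (anodic ring closure). Three processes may defeat it:
- the enol oxygen may close on the other ortho carbon, next to the methoxy group, which is the usual site for acyl-ortho-quinones that lack the methoxy substituent;
- the product catechol may be oxidised further and its quinone consumed by water or acetate;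
- the quinone of one molecule may be attacked by the diketone carbon of another.

Fallback (known chemistry, O1 installed from the start): it sets out from ester 6 and returns at 11, bypassing steps 5 to 8. Commercial 1-(2-hydroxy-4,5-dimethoxyphenyl)ethanone is brominated (NBS, MeCN, 0 °C) at the only position activated by the phenol to give 1-(3-bromo-2-hydroxy-4,5-dimethoxyphenyl)ethanone F1. Its dianion (LiN(SiMe3)2, THF, −78 °C to rt) is acylated by 6 in a Claisen condensation to give 1-[3-(benzyloxy)-4,5-dimethoxyphenyl]-3-(3-bromo-2-hydroxy-4,5-dimethoxyphenyl)propane-1,3-dione F2. Cyclodehydration (p-TsOH, toluene, reflux) gives 2-[3-(benzyloxy)-4,5-dimethoxyphenyl]-8-bromo-6,7-dimethoxy-4H-chromen-4-one F3. Miyaura borylation (B2pin2, Pd(OAc)2, SPhos, KOAc, dioxane, 90 °C) gives the 8-pinacolboronate F4, and oxidation with NaBO3·4H2O in THF–H2O gives 11, from which step 9 follows.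

2. Step 8 (selective 7-O-methylation). Alkylation may not discriminate between the two adjacent phenols and may run on to the dimethyl ether, because the monoanion can shuttle its proton between O7 and O8.

Fallback (transient blocking of O8 in place of kinetic selection): it sets out from 10 and returns at 11. Ac2O/pyridine gives the 7,8-diacetate F5. PhSH/imidazole in NMP at 0 °C removes selectively the acetate of the more acidic 7-phenol, a known selectivity for flavone polyacetates, giving the 8-acetoxy-7-hydroxy compound F6. Mitsunobu methylation (MeOH, PPh3, DIAD, THF) under non-basic conditions gives the 8-acetoxy-7-methoxy compound F7. K2CO3 in MeOH at rt removes the remaining acetate to give 11.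

3. Step 5 (crossed Claisen condensation). Acylation of the ketone enolate by the electron-rich, deactivated benzoate may be slow, so that self-aldol condensation of ketone 4 and retro-Claisen cleavage of the product compete.

Fallback (aldol addition then oxidation in place of ester acylation): it sets out from 4 and returns at 7. Commercial 3-hydroxy-4,5-dimethoxybenzaldehyde is benzylated (BnBr, K2CO3, DMF) to 3-(benzyloxy)-4,5-dimethoxybenzaldehyde F8. The lithium enolate of 4 (LiN(SiMe3)2, THF, −78 °C) adds to F8 to give the racemic β-hydroxy ketone F9. Dess–Martin periodinane in CH2Cl2 oxidises F9 to diketone 7.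

**Further compounds**

F1 | step 7 | 1-(3-bromo-2-hydroxy-4,5-dimethoxyphenyl)ethanone | CC(=O)c1cc(OC)c(OC)c(Br)c1O
F2 | step 7 | 1-[3-(benzyloxy)-4,5-dimethoxyphenyl]-3-(3-bromo-2-hydroxy-4,5-dimethoxyphenyl)propane-1,3-dione | COc1cc(C(=O)CC(=O)c2cc(OC)c(OC)c(Br)c2O)cc(OCc2ccccc2)c1OC
F3 | step 7 | 2-[3-(benzyloxy)-4,5-dimethoxyphenyl]-8-bromo-6,7-dimethoxy-4H-chromen-4-one | COc1cc2c(=O)cc(-c3cc(OC)c(OC)c(OCc4ccccc4)c3)oc2c(Br)c1OC
F4 | step 7 | 2-[3-(benzyloxy)-4,5-dimethoxyphenyl]-6,7-dimethoxy-8-(4,4,5,5-tetramethyl-1,3,2-dioxaborolan-2-yl)-4H-chromen-4-one | COc1cc2c(=O)cc(-c3cc(OC)c(OC)c(OCc4ccccc4)c3)oc2c(B3OC(C)(C)C(C)(C)O3)c1OC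
F5 | step 8 | 2-[3-(benzyloxy)-4,5-dimethoxyphenyl]-6-methoxy-4-oxo-4H-chromene-7,8-diyl diacetate | COc1cc2c(=O)cc(-c3cc(OC)c(OC)c(OCc4ccccc4)c3)oc2c(OC(C)=O)c1OC(C)=O
F6 | step 8 | 2-[3-(benzyloxy)-4,5-dimethoxyphenyl]-7-hydroxy-6-methoxy-4-oxo-4H-chromen-8-yl acetate | COc1cc2c(=O)cc(-c3cc(OC)c(OC)c(OCc4ccccc4)c3)oc2c(OC(C)=O)c1O
F7 | step 8 | 2-[3-(benzyloxy)-4,5-dimethoxyphenyl]-6,7-dimethoxy-4-oxo-4H-chromen-8-yl acetate | COc1cc2c(=O)cc(-c3cc(OC)c(OC)c(OCc4ccccc4)c3)oc2c(OC(C)=O)c1OC
F8 | step 5 | 3-(benzyloxy)-4,5-dimethoxybenzaldehyde | COc1cc(C=O)cc(OCc2ccccc2)c1OC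
F9 | step 5 | 3-[3-(benzyloxy)-4,5-dimethoxyphenyl]-3-hydroxy-1-[3-methoxy-4,5-bis(methoxymethoxy)phenyl]propan-1-one (racemic) | COCOc1cc(C(=O)CC(O)c2cc(OC)c(OC)c(OCc3ccccc3)c2)cc(OC)c1OCOC
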